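**Plan**

- Ring B is a 2,3-dimethoxyhydroquinone: C2'–OH, C3'–OMe, C4'–OMe and C5'–OH in a row, chromone C2 on C1' and the only ring hydrogen on C6'. One oxidation level up it is the para-quinone that a symmetric 3,4-dimethoxy-2,5-dioxygenated furan and a terminal alkyne deliver.
- Retrosynthesis: the target is taken back to a 5-O-benzyl quinone. Cutting C1'–C2' and C5'–C6' gives 5-benzyloxy-2-ethynyl-7-methoxychromone and 3,4-dimethoxy-2,5-bis(trimethylsilyloxy)furan. The alkyne goes back to the C2 aldehyde and ester, and cutting C2–C3 and O1–C2 gives a 2'-hydroxyacetophenone and diethyl oxalate. The furan goes back to di-O-methyltartaric anhydride.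
- Forward: ring A is bought and ring C closes by Claisen condensation and cyclodehydration. The ester is taken to CH2OH, CHO and C≡CH. Ring B closes last by [4+2] cycloaddition with loss of hexamethyldisiloxane, and one hydrogenation reduces the quinone and frees the 5-OH.
- Stereochemistry: the target has no stereocentre. The tartrate centres are flattened in the furan and the bridgeheads of the cycloadduct vanish in the quinone.

Key step: step 10

Remark: the 5-oxygen is carried as a benzyl ether rather than a methyl ether, so that no Lewis acid has to discriminate between the 5-OMe and the two B-ring methyl ethers flanked by free hydroxyls at the end.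

**Route**

Step 1
Reactants: 1 2',6'-dihydroxy-4'-methoxyacetophenone
Product: 2 1-[2-(benzyloxy)-6-hydroxy-4-methoxyphenyl]ethan-1-one
Conditions: BnBr (1.05 equiv), K2CO3, acetone, reflux
Reagents that add atoms: benzyl bromide, BrCc1ccccc1
Why: Williamson etherification should stop at the mono-ether, because the remaining hydroxyl is held in a hydrogen bond to the ketone and is far less nucleophilic; benzyl is chosen because the final hydrogenation removes it.

Step 2
Reactants: 2 1-[2-(benzyloxy)-6-hydroxy-4-methoxyphenyl]ethan-1-one; 3 diethyl oxalate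
Product: 5 ethyl 5-(benzyloxy)-7-methoxy-4-oxo-4H-chromene-2-carboxylate, via aryl diketo ester 4 (not isolated)
Conditions: NaOEt (4 equiv), EtOH, 0 °C to reflux; then HCl in EtOH (to pH 1), 60 °C, 1 h
Reagents that add atoms: none
Why: Crossed Claisen condensation of the ketone enolate with non-enolisable diethyl oxalate, then acid-catalysed cyclodehydration of the phenol onto the α-keto ester carbonyl, is the classical chromone-2-carboxylate synthesis, and brief dilute ethanolic acid should spare the benzyl ether.

Step 3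
Reactants: 5 ethyl 5-(benzyloxy)-7-methoxy-4-oxo-4H-chromene-2-carboxylate
Product: 6 5-(benzyloxy)-2-(hydroxymethyl)-7-methoxy-4H-chromen-4-one
Conditions: NaBH4, MeOH/THF, 0 °C
Reagents that add atoms: none
Why: Chemoselective borohydride reduction is expected because the C2 ester is an activated α-alkoxyacrylate that reacts faster than the vinylogous-ester C4 carbonyl, as known for chromone-2-carboxylates.

Step 4
Reactants: 6 5-(benzyloxy)-2-(hydroxymethyl)-7-methoxy-4H-chromen-4-one
Product: 7 5-(benzyloxy)-7-methoxy-4-oxo-4H-chromene-2-carbaldehyde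
Conditions: activated MnO2 (excess), CH2Cl2, rt; filtered and used at once
Reagents that add atoms: none
Why: MnO2 oxidation of an allylic-type primary alcohol (the CH2OH sits on the C2=C3 bond) should stop at the aldehyde under neutral heterogeneous conditions, as known for 2-hydroxymethyl-4-pyranones.

Step 5
Reactants: 7 5-(benzyloxy)-7-methoxy-4-oxo-4H-chromene-2-carbaldehyde
Product: 8 5-(benzyloxy)-2-ethynyl-7-methoxy-4H-chromen-4-one
Conditions: dimethyl (1-diazo-2-oxopropyl)phosphonate, K2CO3, MeOH, 0 °C to rt, short reaction time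
Reagents that add atoms: dimethyl (1-diazo-2-oxopropyl)phosphonate, CC(=O)C(=[N+]=[N-])P(=O)(OC)OC
Why: Seyferth–Gilbert homologation in its Ohira–Bestmann form should convert the non-enolisable aldehyde into the terminal alkyne by addition of the diazomethylphosphonate anion, loss of phosphate and N2 and 1,2-hydride shift, with low temperature limiting methanol addition to the conjugated product.

Step 6
Reactants: 9 dimethyl L-tartrate
Product: 10 dimethyl (2R,3R)-2,3-dimethoxybutanedioate
Conditions: MeI (excess), Ag2O, Et2O, reflux, dark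
Reagents that add atoms: iodomethane, CI
Why: Purdie methylation etherifies both secondary hydroxyls without a free alkoxide or enolate, so β-elimination and ester condensation are avoided.

Step 7
Reactants: 10 dimethyl (2R,3R)-2,3-dimethoxybutanedioate
Product: 11 (2R,3R)-2,3-dimethoxybutanedioic acid
Conditions: NaOH (2.2 equiv), H2O/MeOH, rt; then HCl to pH 1, evaporation, extraction with hot EtOAc
Reagents that add atoms: sodium hydroxide, [Na+].[OH-]
Why: Ordinary saponification of two methyl esters, with the methyl ethers inert.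

Step 8
Reactants: 11 (2R,3R)-2,3-dimethoxybutanedioic acid
Product: 12 (3R,4R)-3,4-dimethoxyoxolane-2,5-dione
Conditions: AcCl (neat), reflux; volatiles removed in vacuo
Reagents that add atoms: none
Why: Cyclodehydration of a succinic acid to its five-membered anhydride through the mixed anhydride, standard for tartaric acid derivatives.

Step 9
Reactants: 12 (3R,4R)-3,4-dimethoxyoxolane-2,5-dione
Product: 13 3,4-dimethoxy-2,5-bis(trimethylsilyloxy)furan
Conditions: TMSOTf (2.2 equiv), Et3N (3 equiv), Et2O, 0 °C to rt; salt layer removed, bulb-to-bulb distillation, used at once under Ar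
Reagents that add atoms: trimethylsilyl trifluoromethanesulfonate, C[Si](C)(C)OS(=O)(=O)C(F)(F)F
Why: Double soft enolisation and O-silylation of a succinic anhydride gives the 2,5-bis(silyloxy)furan, the second enolisation being driven by aromatisation; both stereocentres become sp2, and the absence of a free enolate should suppress β-loss of methoxide.

Step 10
Reactants: 8 5-(benzyloxy)-2-ethynyl-7-methoxy-4H-chromen-4-one; 13 3,4-dimethoxy-2,5-bis(trimethylsilyloxy)furan
Product: 15 2-[5-(benzyloxy)-7-methoxy-4-oxo-4H-chromen-2-yl]-5,6-dimethoxy-1,4-benzoquinone, via oxanorbornadiene adduct 14 (not isolated)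
Conditions: 13 (1.3 equiv, added in portions), toluene, 100 °C, Ar; then SiO2, CH2Cl2, rt
Reagents that add atoms: none
Why: A thermal, normal-demand concerted [4+2] cycloaddition joins the diene termini C2 and C5 of the tetra-oxygenated furan 13 to the alkyne of 8, whose LUMO is lowered by conjugation through C2=C3 to the C4 carbonyl, and gives the 7-oxanorbornadiene 14. In 14 each bridgehead is a silyl ketal carbon, so a silyloxy lone pair pushes open the oxygen bridge and silyl transfer expels hexamethyldisiloxane, leaving the two bridgeheads as the quinone carbonyls. The closest known reaction type is the Diels–Alder reaction of 2,5-bis(trimethylsilyloxy)furans with acetylenic dienophiles, which gives para-quinones. Ring B is closed as a six-membered carbocycle by intermolecular cycloaddition that forms C1'–C2' and C5'–C6' at once, and the bridge fragmentation then makes it the quinone; no stereocentre survives, since both bridgehead centres of racemic 14 become sp2. Regiochemistry is not an issue because the diene is symmetric, and the alkyne is preferred over the chromone C2=C3 bond because that trisubstituted vinylogous-ester alkene is hindered and electron-rich. Lewis-acid-free conditions in toluene disfavour Michael-type attack through the furan 3-position, and portionwise addition keeps the furan from consuming the quinone, any of which that is reduced in the flask converges in step 11.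

Step 11
Reactants: 15 2-[5-(benzyloxy)-7-methoxy-4-oxo-4H-chromen-2-yl]-5,6-dimethoxy-1,4-benzoquinone
Product: 16 2-(2,5-dihydroxy-3,4-dimethoxyphenyl)-5-hydroxy-7-methoxy-4H-chromen-4-one (CNP0170944.0)
Conditions: H2 (1 atm), 10% Pd/C, EtOAc/MeOH, rt; filtration and concentration under Ar
Reagents that add atoms: none
Why: Catalytic hydrogenation should reduce the quinone to the hydroquinone at once and hydrogenolyse the benzyl aryl ether to the chelated 5-OH, while the chromone C2=C3 bond is expected to stay intact at 1 atm and rt; the air-sensitive hydroquinone is handled under argon.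

**Compound list**

1 | 2',6'-dihydroxy-4'-methoxyacetophenone | CC(=O)c1c(O)cc(OC)cc1O | starting material
2 | 1-[2-(benzyloxy)-6-hydroxy-4-methoxyphenyl]ethan-1-one | CC(=O)c1c(O)cc(OC)cc1OCc1ccccc1 | intermediate
3 | diethyl oxalate | CCOC(=O)C(=O)OCC | starting material
4 | ethyl 4-[2-(benzyloxy)-6-hydroxy-4-methoxyphenyl]-2,4-dioxobutanoate | CCOC(=O)C(=O)CC(=O)c1c(O)cc(OC)cc1OCc1ccccc1 | intermediate (not isolated)
5 | ethyl 5-(benzyloxy)-7-methoxy-4-oxo-4H-chromene-2-carboxylate | CCOC(=O)c1cc(=O)c2c(OCc3ccccc3)cc(OC)cc2o1 | intermediate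
6 | 5-(benzyloxy)-2-(hydroxymethyl)-7-methoxy-4H-chromen-4-one | OCc1cc(=O)c2c(OCc3ccccc3)cc(OC)cc2o1 | intermediate
7 | 5-(benzyloxy)-7-methoxy-4-oxo-4H-chromene-2-carbaldehyde | O=Cc1cc(=O)c2c(OCc3ccccc3)cc(OC)cc2o1 | intermediate
8 | 5-(benzyloxy)-2-ethynyl-7-methoxy-4H-chromen-4-one | C#Cc1cc(=O)c2c(OCc3ccccc3)cc(OC)cc2o1 | intermediate
9 | dimethyl L-tartrate, (2R,3R) | COC(=O)[C@H](O)[C@@H](O)C(=O)OC | starting material
10 | dimethyl (2R,3R)-2,3-dimethoxybutanedioate | COC(=O)[C@H](OC)[C@@H](OC)C(=O)OC | intermediate
11 | (2R,3R)-2,3-dimethoxybutanedioic acid | OC(=O)[C@H](OC)[C@@H](OC)C(O)=O | intermediate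
12 | (3R,4R)-3,4-dimethoxyoxolane-2,5-dione | O=C1[C@H](OC)[C@@H](OC)C(=O)O1 | intermediate
13 | 3,4-dimethoxy-2,5-bis(trimethylsilyloxy)furan | COc1c(O[Si](C)(C)C)oc(O[Si](C)(C)C)c1OC | intermediate
14 | 2-[5-(benzyloxy)-7-methoxy-4-oxo-4H-chromen-2-yl]-5,6-dimethoxy-1,4-bis(trimethylsilyloxy)-7-oxabicyclo[2.2.1]hepta-2,5-diene (racemic, one enantiomer written) | COC1=C(OC)[C@@]2(O[Si](C)(C)C)C(c3cc(=O)c4c(OCc5ccccc5)cc(OC)cc4o3)=C[C@]1(O[Si](C)(C)C)O2 | intermediate (not isolated)
15 | 2-[5-(benzyloxy)-7-methoxy-4-oxo-4H-chromen-2-yl]-5,6-dimethoxy-1,4-benzoquinone | COC1=C(OC)C(=O)C(c2cc(=O)c3c(OCc4ccccc4)cc(OC)cc3o2)=CC1=O | intermediate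
16 | 2-(2,5-dihydroxy-3,4-dimethoxyphenyl)-5-hydroxy-7-methoxy-4H-chromen-4-one | COc1cc(O)c2c(=O)cc(-c3cc(O)c(OC)c(OC)c3O)oc2c1 | target

**Step count and risks**

Total steps: 11. Longest linear sequence: 7 steps (steps 1, 2, 3, 4, 5, 10 and 11, from compound 1). The furan branch (steps 6 to 9) joins at step 10.

Step 10. The cycloaddition may be slow on an alkyne that is activated only vinylogously. The furan may instead attack in a Michael sense through its 3-position, or be consumed by the quinone as it forms, through electron transfer or a second cycloaddition. The fallback sets out from furan 13 and acetophenone 2 and comes back at target 16. It keeps the furan cycloaddition for ring B but uses a much stronger dienophile and builds ring C afterwards. Furan 13 and methyl propiolate in CH2Cl2 at rt should give methyl 5,6-dimethoxy-1,4-bis(trimethylsilyloxy)-7-oxabicyclo[2.2.1]hepta-2,5-diene-2-carboxylate F1, which sheds hexamethyldisiloxane to methyl 4,5-dimethoxy-3,6-dioxocyclohexa-1,4-diene-1-carboxylate F2. Aqueous Na2S2O4 in the work-up reduces it to methyl 2,5-dihydroxy-3,4-dimethoxybenzoate F3, and BnBr with K2CO3 in DMF gives methyl 2,5-bis(benzyloxy)-3,4-dimethoxybenzoate F4. The lithium dianion of 2 (LiN(SiMe3)2, THF, −78 °C to rt) is acylated by F4 in a Claisen condensation to 1-[2-(benzyloxy)-6-hydroxy-4-methoxyphenyl]-3-[2,5-bis(benzyloxy)-3,4-dimethoxyphenyl]propane-1,3-dione F5. Catalytic H2SO4 in AcOH closes ring C to 5-(benzyloxy)-2-[2,5-bis(benzyloxy)-3,4-dimethoxyphenyl]-7-methoxy-4H-chromen-4-one F6, and hydrogenolysis over Pd/C gives 16.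

Step 9. Methanol may be lost by β-elimination during enolisation (leading to methoxymaleic anhydride), the second silylation may stall, or the furan may hydrolyse during isolation. The fallback sets out from alkyne 8 and comes back at quinone 15, replacing the silyloxyfuran by commercial 3,4-dimethoxyfuran and adding the missing oxygen afterwards. Heating 8 with 3,4-dimethoxyfuran in toluene should give 5-(benzyloxy)-2-(5,6-dimethoxy-7-oxabicyclo[2.2.1]hepta-2,5-dien-2-yl)-7-methoxy-4H-chromen-4-one F7. Catalytic CF3CO2H in CH2Cl2 opens the oxygen bridge to the two regioisomeric phenols 5-(benzyloxy)-2-(2-hydroxy-3,4-dimethoxyphenyl)-7-methoxy-4H-chromen-4-one F8 and 5-(benzyloxy)-2-(3-hydroxy-4,5-dimethoxyphenyl)-7-methoxy-4H-chromen-4-one F9. Both carry hydrogen para to the hydroxyl, so Teuber oxidation of the mixture with Fremy's salt, ON(SO3K)2, in buffered aqueous acetone converges on 15.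

Step 5. Methanol or methoxide may add to the pyranone of the aldehyde or to the conjugated alkyne once formed, and carbonate may open the pyranone ring. The fallback sets out from aldehyde 7 and comes back at alkyne 8 without any nucleophilic alcohol. CBr4 and PPh3 in CH2Cl2 at 0 °C (Corey–Fuchs olefination) give 5-(benzyloxy)-2-(2,2-dibromoethenyl)-7-methoxy-4H-chromen-4-one F10. Bu3SnH with catalytic Pd(PPh3)4 (zerovalent palladium) in toluene removes the trans bromine selectively to give 5-(benzyloxy)-2-[(Z)-2-bromoethenyl]-7-methoxy-4H-chromen-4-one F11. Bu4NF in DMF at rt then effects anti-elimination of HBr to 8.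

**Further compounds**

F1 | step 10 | methyl 5,6-dimethoxy-1,4-bis(trimethylsilyloxy)-7-oxabicyclo[2.2.1]hepta-2,5-diene-2-carboxylate (racemic, one enantiomer written) | COC(=O)C1=C[C@]2(O[Si](C)(C)C)O[C@@]1(O[Si](C)(C)C)C(OC)=C2OC
F2 | step 10 | methyl 4,5-dimethoxy-3,6-dioxocyclohexa-1,4-diene-1-carboxylate | COC(=O)C1=CC(=O)C(OC)=C(OC)C1=O
F3 | step 10 | methyl 2,5-dihydroxy-3,4-dimethoxybenzoate | COC(=O)c1cc(O)c(OC)c(OC)c1O
F4 | step 10 | methyl 2,5-bis(benzyloxy)-3,4-dimethoxybenzoate | COC(=O)c1cc(OCc2ccccc2)c(OC)c(OC)c1OCc1ccccc1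
F5 | step 10 | 1-[2-(benzyloxy)-6-hydroxy-4-methoxyphenyl]-3-[2,5-bis(benzyloxy)-3,4-dimethoxyphenyl]propane-1,3-dione | O=C(CC(=O)c1cc(OCc2ccccc2)c(OC)c(OC)c1OCc1ccccc1)c1c(O)cc(OC)cc1OCc1ccccc1
F6 | step 10 | 5-(benzyloxy)-2-[2,5-bis(benzyloxy)-3,4-dimethoxyphenyl]-7-methoxy-4H-chromen-4-one | COc1cc(OCc2ccccc2)c2c(=O)cc(-c3cc(OCc4ccccc4)c(OC)c(OC)c3OCc3ccccc3)oc2c1
F7 | step 9 | 5-(benzyloxy)-2-(5,6-dimethoxy-7-oxabicyclo[2.2.1]hepta-2,5-dien-2-yl)-7-methoxy-4H-chromen-4-one (racemic, one enantiomer written) | COC1=C(OC)[C@@H]2O[C@H]1C=C2c1cc(=O)c2c(OCc3ccccc3)cc(OC)cc2o1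
F8 | step 9 | 5-(benzyloxy)-2-(2-hydroxy-3,4-dimethoxyphenyl)-7-methoxy-4H-chromen-4-one | COc1ccc(-c2cc(=O)c3c(OCc4ccccc4)cc(OC)cc3o2)c(O)c1OC
F9 | step 9 | 5-(benzyloxy)-2-(3-hydroxy-4,5-dimethoxyphenyl)-7-methoxy-4H-chromen-4-one | COc1cc(-c2cc(=O)c3c(OCc4ccccc4)cc(OC)cc3o2)cc(O)c1OC
F10 | step 5 | 5-(benzyloxy)-2-(2,2-dibromoethenyl)-7-methoxy-4H-chromen-4-one | BrC(Br)=Cc1cc(=O)c2c(OCc3ccccc3)cc(OC)cc2o1
F11 | step 5 | 5-(benzyloxy)-2-[(Z)-2-bromoethenyl]-7-methoxy-4H-chromen-4-one | Br/C=C\c1cc(=O)c2c(OCc3ccccc3)cc(OC)cc2o1
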